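**Plan**
Cuts (isoquinoline numbering): first C1–CH3, leading back to a lactam C1=O. Next N2–C1 and C3–C4, leading back to an o-toluate methyl group and an N-sulfinyl acetaldimine. Last, C4a–C5 and C6–C7 of ring A.
Enabling feature: in ring A (C4a, C5, C6, C7, C8, C8a) the run C4a(CH2)–C8a(C1 carbon)–C8(OMe)–C7(H) is the C6(CH3)–C5(CO2Me)–C4(OMe)–C3(H) diene of a 2-pyrone. The adjacent pair C5(naphthyl)–C6(O) is an aryl ynol ether, and loss of the pyrone O1–C2 bridge as CO2 leaves the arene.
Forward order: the second naphthalene ring by aryne–dienolate annulation, then alkynylation and oxidation to the siloxyalkyne. The pyrone ring comes from methyl acetoacetate and malonyl dichloride, ring A from [4+2]/retro-[4+2], the nitrogen ring from lactamisation, and the C1 methyl group is added last.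
Stereochemistry: C3 (S) is set by addition of the laterally lithiated toluate to the p-toluenesulfinyl imine of acetaldehyde, and no later step touches C3.

Key step: step 9

Assumption: the SMILES fixes only C3 (S) and leaves the rotationally hindered C5–C1' biaryl axis undefined, so the axis is not controlled. It forms racemic in the cycloaddition. From the sulfinimine addition onwards each compound is the pair of axial diastereomers with uniform 3S configuration, separable by chromatography at the lactam stage if one rotamer is wanted.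

Step 1
Reactants: 1 3,3-dimethylacryloyl chloride
Product: 2 N,N-diethyl-3-methylbut-2-enamide
Conditions: Et2NH (2.2 equiv), CH2Cl2, 0 °C → rt
Reagents that add atoms: diethylamine, CCNCC
Why: N-Acylation of a secondary amine by an acid chloride (Schotten–Baumann type), the second equivalent of amine binding the HCl and the conjugated C=C staying untouched at this temperature.

Step 2
Reactants: 2 N,N-diethyl-3-methylbut-2-enamide; 3 3-bromoanisole
Product: 6 8-methoxy-3-methylnaphthalen-1-ol, via lithium dienolate 4 (not isolated), via 3-methoxybenzyne 5 (not isolated)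
Conditions: LiN(iPr)2 (3 equiv), THF, −78 °C → rt; aq HCl
Reagents that add atoms: none
Why: Aryne–dienolate annulation: the base converts 2 into its extended enolate 4 and 3, deprotonated between Br and OMe, into aryne 5, the γ-carbon of 4 adds to the aryne carbon remote from the methoxy group so that the aryl anion arises next to it, and this anion closes onto the amide carbonyl, loss of LiNEt2 and tautomerisation giving the naphthol with OH and OMe in the peri positions.

Step 3
Reactants: 6 8-methoxy-3-methylnaphthalen-1-ol
Product: 7 1,8-dimethoxy-3-methylnaphthalene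
Conditions: NaH, MeI, DMF, 0 °C → rt
Reagents that add atoms: iodomethane, CI
Why: Williamson ether synthesis, in which full deprotonation with NaH overcomes the hydrogen bond of the peri OH to the neighbouring methoxy oxygen.

Step 4
Reactants: 7 1,8-dimethoxy-3-methylnaphthalene
Product: 8 1-iodo-4,5-dimethoxy-2-methylnaphthalene
Conditions: NIS (1.0 equiv), TFA (cat.), MeCN, 0 °C → rt
Reagents that add atoms: N-iodosuccinimide, O=C1CCC(=O)N1I
Why: Electrophilic aromatic iodination: C4 of 7 is an α-position, para to the C1 methoxy group and ortho to the methyl group, and thus the most activated site, in line with the halogenation of 2-methylnaphthalene at C1.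

Step 5
Reactants: 8 1-iodo-4,5-dimethoxy-2-methylnaphthalene
Product: 9 [(4,5-dimethoxy-2-methylnaphthalen-1-yl)ethynyl]trimethylsilane
Conditions: Me3SiC≡CH, PdCl2(PPh3)2 (cat.), CuI (cat.), Et3N, THF, 60 °C
Reagents that add atoms: ethynyl(trimethyl)silane, C#C[Si](C)(C)C
Why: Sonogashira coupling: the aryl iodide adds readily to zerovalent palladium, and the rod-shaped copper acetylide is the least demanding carbon partner for a position flanked by a methyl group and a peri hydrogen.

Step 6
Reactants: 9 [(4,5-dimethoxy-2-methylnaphthalen-1-yl)ethynyl]trimethylsilane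
Product: 12 [(4,5-dimethoxy-2-methylnaphthalen-1-yl)ethynyloxy]tri(propan-2-yl)silane, via lithium acetylide 10 (not isolated), via lithium ynolate 11 (not isolated)
Conditions: MeLi, THF, 0 °C → rt; t-BuOOLi (from t-BuOOH and LiN(SiMe3)2), THF, −78 → 0 °C; TIPSOTf, −78 → 0 °C
Reagents that add atoms: tert-butyl hydroperoxide, CC(C)(C)OO; triisopropylsilyl trifluoromethanesulfonate, CC(C)[Si](OS(=O)(=O)C(F)(F)F)(C(C)C)C(C)C
Why: Methyllithium attacks silicon and releases acetylide 10, the acetylide carbon displaces tert-butoxide from the electrophilic oxygen of lithium tert-butyl peroxide (known oxenoid oxidation of lithium acetylides to ynolates), and the bulky silyl triflate traps ynolate 11 on oxygen to give a siloxyalkyne that tolerates chromatography and heating.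

Step 7
Reactants: 13 methyl acetoacetate; 14 malonyl dichloride
Product: 15 methyl 4-hydroxy-6-methyl-2-oxo-2H-pyran-5-carboxylate
Conditions: 1:1, CH2Cl2, reflux (HCl swept out with N2)
Reagents that add atoms: none
Why: Known hydroxypyrone synthesis from β-keto esters and malonyl dichloride: C-acylation at the active methylene carbon and O-acylation of the ketone enol by the second acyl chloride close the lactone, and enolisation gives the 4-hydroxy-2-pyrone.

Step 8
Reactants: 15 methyl 4-hydroxy-6-methyl-2-oxo-2H-pyran-5-carboxylate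
Product: 16 methyl 4-methoxy-6-methyl-2-oxo-2H-pyran-5-carboxylate
Conditions: Me2SO4, K2CO3, acetone, reflux
Reagents that add atoms: dimethyl sulfate, COS(=O)(=O)OC
Why: O-Alkylation of a vinylogous acid: with the hard electrophile dimethyl sulfate and carbonate base, 4-hydroxy-2-pyrones are methylated on the 4-oxygen, which keeps the 2-pyrone rather than the 4-pyrone form.

Step 9
Reactants: 16 methyl 4-methoxy-6-methyl-2-oxo-2H-pyran-5-carboxylate; 12 [(4,5-dimethoxy-2-methylnaphthalen-1-yl)ethynyloxy]tri(propan-2-yl)silane
Product: 18 methyl 3-(4,5-dimethoxy-2-methylnaphthalen-1-yl)-6-methoxy-2-methyl-4-[tri(propan-2-yl)silyloxy]benzoate, via bicyclic lactone 17 (not isolated)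
Conditions: 16 (2 equiv), toluene (1 M), sealed tube, Ar, 150 °C
Reagents that add atoms: none
Why: The electron-rich ynol ether and the electron-poor 2-pyrone combine in an inverse-electron-demand Diels–Alder reaction that is strongly asynchronous (at the limit stepwise through a silyl ketenium/pyrone dienolate ion pair), the nucleophilic naphthyl-bearing alkyne carbon bonding to pyrone C6 and the oxygen-bearing carbon to pyrone C3. The 2-oxabicyclo[2.2.2]octadienone 17 then expels CO2 by retro-[4+2], which is irreversible and aromatises ring A. The closest known reactions are the decarboxylative benzannulations of coumalates and of 6-methyl-5-alkoxycarbonyl-2-pyrones with ynamines, alkoxyalkynes and (under gold catalysis) siloxyalkynes, together with Diels–Alder syntheses of hindered biaryls from arylalkynes. The one ring closed is the six-membered carbocycle, formed by intermolecular [4+2] cycloaddition (C4a–C5 and C6–C7 bonds in isoquinoline numbering). No stereocentre arises and the C5–C1' axis is born racemic. The step needs regioselectivity, and matched polarity secures it: C6 is the β-carbon of the C5 acrylate and the far end of the dienyl lactone, the 4-methoxy group makes C3 the electron-rich terminus that captures the ketenium carbon, and the linear alkyne keeps the naphthyl group away from the 6-methyl group until late in bond formation.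

Step 10
Reactants: 18 methyl 3-(4,5-dimethoxy-2-methylnaphthalen-1-yl)-6-methoxy-2-methyl-4-[tri(propan-2-yl)silyloxy]benzoate
Product: 20 methyl 3-(4,5-dimethoxy-2-methylnaphthalen-1-yl)-4,6-dimethoxy-2-methylbenzoate, via caesium phenoxide 19 (not isolated)
Conditions: CsF, MeI, DMF, rt
Reagents that add atoms: iodomethane, CI
Why: Fluoride cleaves the aryl silyl ether (strong Si–F bond, good phenoxide leaving group) and phenoxide 19 is methylated in the same flask (Williamson ether synthesis), the methyl ester being inert to both reagents.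

Step 11
Reactants: 21 4-methylbenzenesulfinamide; 22 acetaldehyde
Product: 23 (E)-N-ethylidene-4-methylbenzenesulfinamide
Conditions: Ti(OEt)4, CH2Cl2, rt
Reagents that add atoms: none
Why: Lewis-acid-mediated dehydrative condensation of a primary sulfinamide with an aldehyde, Ti(OEt)4 acting as activator and water scavenger, the sulfur stereocentre taking no part and the E-imine forming.

Step 12
Reactants: 20 methyl 3-(4,5-dimethoxy-2-methylnaphthalen-1-yl)-4,6-dimethoxy-2-methylbenzoate; 23 (E)-N-ethylidene-4-methylbenzenesulfinamide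
Product: 25 methyl 3-(4,5-dimethoxy-2-methylnaphthalen-1-yl)-4,6-dimethoxy-2-{(2S)-2-[(4-methylbenzenesulfinyl)amino]propyl}benzoate, via benzylic lithium 24 (not isolated)
Conditions: LiN(iPr)2, THF, −78 °C; 23 (1.5 equiv, the enantiomer that delivers the drawn C3 configuration), −78 °C; H2O
Reagents that add atoms: none
Why: Lateral lithiation of an o-toluate (the anion is an extended ester enolate, whereas the naphthyl methyl group has no such activation) followed by 1,2-addition to an N-sulfinyl aldimine, a known pairing for lithiated o-toluic acid derivatives; lithium bound to the sulfinyl oxygen organises a six-membered chair with the p-tolyl group equatorial, which delivers the carbanion to the face of the E-imine chosen by the sulfinyl enantiomer; attack on the Re face sets C3 as S, and any 3R adduct is a diastereomer removable by chromatography.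

Step 13
Reactants: 25 methyl 3-(4,5-dimethoxy-2-methylnaphthalen-1-yl)-4,6-dimethoxy-2-{(2S)-2-[(4-methylbenzenesulfinyl)amino]propyl}benzoate
Product: 27 (3S)-5-(4,5-dimethoxy-2-methylnaphthalen-1-yl)-6,8-dimethoxy-3-methyl-3,4-dihydroisoquinolin-1(2H)-one, via amino ester hydrochloride 26 (not isolated)
Conditions: HCl (4 M in dioxane), MeOH, rt; evaporate; NaOMe, MeOH, 65 °C
Reagents that add atoms: none
Why: Acid methanolysis of the S–N bond frees the amine as its salt 26, and after neutralisation the amine attacks the neighbouring ester in a 6-exo-trig aminolysis (lactamisation) promoted by methoxide, C3 carrying no acidic hydrogen and keeping its configuration.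

Step 14
Reactants: 27 (3S)-5-(4,5-dimethoxy-2-methylnaphthalen-1-yl)-6,8-dimethoxy-3-methyl-3,4-dihydroisoquinolin-1(2H)-one
Product: 29 O-methylancistrocladinine, (3S)-5-(4,5-dimethoxy-2-methylnaphthalen-1-yl)-6,8-dimethoxy-1,3-dimethyl-3,4-dihydroisoquinoline, via imidoyl triflate 28 (not isolated)
Conditions: Tf2O, 2-fluoropyridine, CH2Cl2, −78 → 0 °C; MeMgBr (2.5 equiv), −78 °C → rt; aq NaHCO3
Reagents that add atoms: methylmagnesium bromide, C[Mg]Br
Why: Electrophilic amide activation: triflic anhydride and the weakly nucleophilic base convert the secondary lactam into imidoyl triflate 28, the Grignard reagent replaces triflate by addition–elimination at C1 (known ketimine synthesis from secondary amides), and the ketimine formed is too poor an electrophile for a second addition, while C3 is not affected.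

**Compound list**
1 | 3,3-dimethylacryloyl chloride | CC(C)=CC(Cl)=O | starting material
2 | N,N-diethyl-3-methylbut-2-enamide | CCN(CC)C(=O)C=C(C)C | intermediate
3 | 3-bromoanisole | COc1cccc(Br)c1 | starting material
4 | lithium dienolate of 2 (lithium 1-(diethylamino)-3-methylbuta-1,3-dien-1-olate) | [Li]OC(=CC(C)=C)N(CC)CC | intermediate
5 | 3-methoxybenzyne (1-methoxy-2,3-didehydrobenzene) | COC1=CC=CC#C1 | intermediate
6 | 8-methoxy-3-methylnaphthalen-1-ol | COc1cccc2cc(C)cc(O)c12 | intermediate
7 | 1,8-dimethoxy-3-methylnaphthalene | COc1cccc2cc(C)cc(OC)c12 | intermediate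
8 | 1-iodo-4,5-dimethoxy-2-methylnaphthalene | COc1cc(C)c(I)c2cccc(OC)c12 | intermediate
9 | [(4,5-dimethoxy-2-methylnaphthalen-1-yl)ethynyl]trimethylsilane | COc1cc(C)c(C#C[Si](C)(C)C)c2cccc(OC)c12 | intermediate
10 | lithium (4,5-dimethoxy-2-methylnaphthalen-1-yl)acetylide | COc1cc(C)c(C#C[Li])c2cccc(OC)c12 | intermediate
11 | lithium 2-(4,5-dimethoxy-2-methylnaphthalen-1-yl)ethynolate | COc1cc(C)c(C#CO[Li])c2cccc(OC)c12 | intermediate
12 | [(4,5-dimethoxy-2-methylnaphthalen-1-yl)ethynyloxy]tri(propan-2-yl)silane | CC(C)[Si](OC#Cc1c(C)cc(OC)c2c(OC)cccc12)(C(C)C)C(C)C | intermediate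
13 | methyl acetoacetate | CC(=O)CC(=O)OC | starting material
14 | malonyl dichloride | O=C(Cl)CC(Cl)=O | starting material
15 | methyl 4-hydroxy-6-methyl-2-oxo-2H-pyran-5-carboxylate | COC(=O)c1c(C)oc(=O)cc1O | intermediate
16 | methyl 4-methoxy-6-methyl-2-oxo-2H-pyran-5-carboxylate | COC(=O)c1c(C)oc(=O)cc1OC | intermediate
17 | methyl 7-(4,5-dimethoxy-2-methylnaphthalen-1-yl)-5-methoxy-1-methyl-3-oxo-8-[tri(propan-2-yl)silyloxy]-2-oxabicyclo[2.2.2]octa-5,7-diene-6-carboxylate (racemic) | CC12OC(=O)C(C(OC)=C1C(=O)OC)C(O[Si](C(C)C)(C(C)C)C(C)C)=C2c1c(C)cc(OC)c2c(OC)cccc12 | intermediate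
18 | methyl 3-(4,5-dimethoxy-2-methylnaphthalen-1-yl)-6-methoxy-2-methyl-4-[tri(propan-2-yl)silyloxy]benzoate | COC(=O)c1c(OC)cc(O[Si](C(C)C)(C(C)C)C(C)C)c(-c2c(C)cc(OC)c3c(OC)cccc23)c1C | intermediate
19 | caesium 2-(4,5-dimethoxy-2-methylnaphthalen-1-yl)-5-methoxy-4-(methoxycarbonyl)-3-methylphenoxide | COC(=O)c1c(OC)cc([O-])c(-c2c(C)cc(OC)c3c(OC)cccc23)c1C.[Cs+] | intermediate
20 | methyl 3-(4,5-dimethoxy-2-methylnaphthalen-1-yl)-4,6-dimethoxy-2-methylbenzoate | COC(=O)c1c(OC)cc(OC)c(-c2c(C)cc(OC)c3c(OC)cccc23)c1C | intermediate
21 | 4-methylbenzenesulfinamide (one enantiomer; sulfur stereochemistry not shown in 21, 23 and 25) | Cc1ccc(cc1)S(=O)N | starting material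
22 | acetaldehyde | CC=O | starting material
23 | (E)-N-ethylidene-4-methylbenzenesulfinamide | Cc1ccc(cc1)S(=O)/N=C/C | intermediate
24 | benzylic lithium derivative of 20 (lithiated at the 2-methyl group) | COC(=O)c1c(OC)cc(OC)c(-c2c(C)cc(OC)c3c(OC)cccc23)c1C[Li] | intermediate
25 | methyl 3-(4,5-dimethoxy-2-methylnaphthalen-1-yl)-4,6-dimethoxy-2-{(2S)-2-[(4-methylbenzenesulfinyl)amino]propyl}benzoate | COC(=O)c1c(OC)cc(OC)c(-c2c(C)cc(OC)c3c(OC)cccc23)c1C[C@H](C)NS(=O)c1ccc(C)cc1 | intermediate
26 | methyl 2-[(2S)-2-aminopropyl]-3-(4,5-dimethoxy-2-methylnaphthalen-1-yl)-4,6-dimethoxybenzoate hydrochloride | COC(=O)c1c(OC)cc(OC)c(-c2c(C)cc(OC)c3c(OC)cccc23)c1C[C@H](C)[NH3+].[Cl-] | intermediate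
27 | (3S)-5-(4,5-dimethoxy-2-methylnaphthalen-1-yl)-6,8-dimethoxy-3-methyl-3,4-dihydroisoquinolin-1(2H)-one | COc1cc(OC)c(-c2c(C)cc(OC)c3c(OC)cccc23)c2c1C(=O)N[C@@H](C)C2 | intermediate
28 | (3S)-5-(4,5-dimethoxy-2-methylnaphthalen-1-yl)-6,8-dimethoxy-3-methyl-3,4-dihydroisoquinolin-1-yl trifluoromethanesulfonate | COc1cc(OC)c(-c2c(C)cc(OC)c3c(OC)cccc23)c2c1C(OS(=O)(=O)C(F)(F)F)=N[C@@H](C)C2 | intermediate
29 | O-methylancistrocladinine, (3S)-5-(4,5-dimethoxy-2-methylnaphthalen-1-yl)-6,8-dimethoxy-1,3-dimethyl-3,4-dihydroisoquinoline | COc1cc(OC)c(-c2c(C)cc(OC)c3c(OC)cccc23)c2c1C(C)=N[C@@H](C)C2 | target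

**Step count**
Total: 14 steps. Longest linear sequence: 11 steps (steps 1–6, 9, 10, 12, 13, 14).

**Steps most likely to fail**

Step 9. Bond formation between the methyl-bearing pyrone C6 and the naphthyl-bearing alkyne carbon may be slowed by steric compression. O-to-C silyl migration and oligomerisation of the ynol ether could then consume the alkyne first. The fallback makes the biaryl bond by cross-coupling instead of building ring A around it, and it sets out from 8. Iodine–lithium exchange (n-BuLi, THF, −78 °C) would give (4,5-dimethoxy-2-methylnaphthalen-1-yl)lithium F1. Treatment with B(OMe)3 and aq HCl would then give (4,5-dimethoxy-2-methylnaphthalen-1-yl)boronic acid F2. Purchased methyl 2,4-dimethoxy-6-methylbenzoate F3 is brominated (NBS, MeCN) para to its 2-methoxy group to give methyl 3-bromo-4,6-dimethoxy-2-methylbenzoate F4. Suzuki–Miyaura coupling of F2 with F4 (Pd(OAc)2, SPhos, K3PO4, toluene/H2O, 100 °C) comes back to the route at 20.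

Step 12. Proton transfer from the enolisable acetaldimine to the benzylic anion may quench the nucleophile. Facial selectivity may also erode for the axial rotamer whose naphthyl group opposes the sulfinyl-directed approach. The fallback sets C3 by hydride delivery to a ketimine instead of carbanion addition to an aldimine, and it sets out from 20. Anion 24 is generated with LiN(iPr)2 (2.2 equiv). Acylation with N-methoxy-N-methylacetamide would give methyl 3-(4,5-dimethoxy-2-methylnaphthalen-1-yl)-4,6-dimethoxy-2-(2-oxopropyl)benzoate F5. Condensation with (S)-2-methylpropane-2-sulfinamide (Ti(OEt)4, THF, 65 °C) would give the (S,E)-N-tert-butanesulfinyl ketimine F6. NaBH4 at −48 °C should reduce it through the cyclic transition state bound to the sulfinyl oxygen, giving the (S at sulfur, 2S at carbon) tert-butanesulfinamide F7. HCl in MeOH then comes back to the route at 26.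

Step 14. Activation of the hindered, electron-rich lactam may stay incomplete. Triflic anhydride may attack the methoxylated rings, or the Grignard reagent may act only as a base. The fallback replaces addition to an activated amide by a cross-coupling, and it sets out from 27. POCl3 (toluene, 90 °C) would give (3S)-1-chloro-5-(4,5-dimethoxy-2-methylnaphthalen-1-yl)-6,8-dimethoxy-3-methyl-3,4-dihydroisoquinoline F8. Iron-catalysed Kumada-type coupling of this imidoyl chloride with MeMgBr (Fe(acac)3 cat., THF/NMP, 0 °C) arrives at 29.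

**Further compounds**
F1 | step 9 | (4,5-dimethoxy-2-methylnaphthalen-1-yl)lithium | [Li]c1c(C)cc(OC)c2c(OC)cccc12
F2 | step 9 | (4,5-dimethoxy-2-methylnaphthalen-1-yl)boronic acid | OB(O)c1c(C)cc(OC)c2c(OC)cccc12
F3 | step 9 | methyl 2,4-dimethoxy-6-methylbenzoate (purchased) | COC(=O)c1c(C)cc(OC)cc1OC
F4 | step 9 | methyl 3-bromo-4,6-dimethoxy-2-methylbenzoate | COC(=O)c1c(OC)cc(OC)c(Br)c1C
F5 | step 12 | methyl 3-(4,5-dimethoxy-2-methylnaphthalen-1-yl)-4,6-dimethoxy-2-(2-oxopropyl)benzoate | COC(=O)c1c(OC)cc(OC)c(-c2c(C)cc(OC)c3c(OC)cccc23)c1CC(C)=O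
F6 | step 12 | methyl 3-(4,5-dimethoxy-2-methylnaphthalen-1-yl)-4,6-dimethoxy-2-[(2E)-2-{[(S)-2-methylpropane-2-sulfinyl]imino}propyl]benzoate | COC(=O)c1c(OC)cc(OC)c(-c2c(C)cc(OC)c3c(OC)cccc23)c1C/C(C)=N/[S@@](=O)C(C)(C)C
F7 | step 12 | methyl 3-(4,5-dimethoxy-2-methylnaphthalen-1-yl)-4,6-dimethoxy-2-[(2S)-2-{[(S)-2-methylpropane-2-sulfinyl]amino}propyl]benzoate | COC(=O)c1c(OC)cc(OC)c(-c2c(C)cc(OC)c3c(OC)cccc23)c1C[C@H](C)N[S@@](=O)C(C)(C)C
F8 | step 14 | (3S)-1-chloro-5-(4,5-dimethoxy-2-methylnaphthalen-1-yl)-6,8-dimethoxy-3-methyl-3,4-dihydroisoquinoline | COc1cc(OC)c(-c2c(C)cc(OC)c3c(OC)cccc23)c2c1C(Cl)=N[C@@H](C)C2
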